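## Structural features

The target is a labdane-type diterpenoid acid. Ring A (C1–C5, C10) and ring B (C5–C10) form a decalin that carries a gem-dimethyl group on C4, an angular methyl on C10, a tertiary acetate on C8 and, on C9, the chain C11–C15 ending in the carboxylic acid, with a methyl-bearing stereocentre at C13 (S). The rings are cis-fused: H5 and the C10 methyl lie on the same face, called β here (5R,10S), so the compound is a 5-epi-labdane. The C9 chain (9R) and the C8 methyl are also β, and the acetoxy group is α (8R). C5, C10, C9 and C8 form an unbroken row of four stereocentres, two of them fully substituted, whereas C13 is too far from the rings to be controlled by them. The tertiary acetate is hard to form and easily lost by elimination under acid, and the same holds for the tertiary alcohol that precedes it. In intermediates, a C9 centre next to a C8 ketone and a C5 centre γ to an enone can epimerise. The real difficulty is the crowded core: a quaternary C10 set between the branched C9 and C5, whose neighbour C4 carries an axial methyl, with the cis fusion and the correct face at C8. The feature exploited is that C8, C9 and C10 are contiguous in ring B and C8 is oxygenated. With a C8 ketone conjugated to a C9=C10 double bond, C10 is the electrophilic β-carbon and C9 becomes the nucleophilic α-carbon once methyl has been transferred. The angular methyl and the C9–C11 bond can therefore be attached across one bond in one flask, and the carbonyl stays for the acetate.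

## Logic of the disconnections

26 to 24: the acetyl–oxygen bond at C8 is cut. The tertiary ester is the most fragile group and is made last. The gain is that every earlier step handles only an alcohol or its precursor. The forward step must acylate a hindered tertiary hydroxyl beside a free acid, which passes through 25 and needs a mild hydrolytic work-up.

24 to 23 to 22: the C8–O bond and the C17–H bond are cut, so the tertiary alcohol becomes an exocyclic C8=C17 alkene. The reason is that the alkene is inert to organometallic reagents and can mask the alcohol during side-chain construction. A free C8 alkoxide would displace a C12 halide to give the 8,12-ether, and a hydride used before the coupling would reduce that halide. The gain is that C8 is reduced to a choice of face on a trigonal carbon. The demand is α-face epoxidation and a hydride that opens the epoxide at C17 without reducing the carboxylate.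

22 to 19 and 20: the C12–C13 bond is cut. C13 cannot be controlled from the ring, so it is taken from the chiral pool as 20, and the whole C13–C16 unit with the acid arrives in one step. The demand is a C12 organometallic made from 19 (through 21) that opens 20 at the β-carbon with inversion, not at the acyl carbon.

19 to 18 to 17 to 16 to 14: the C8=C17 bond is traced back to the C8 ketone, the C12–Br bond to an alcohol and then an aldehyde, and the aldehyde to the terminal alkene of an allyl group. The gain is that all of it derives from a simple allyl ketone. The demands are a chemoselective aldehyde reduction and a non-basic methylenation, so that C9 next to the ketone is never enolised.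

14 to 11, 2 and 12: the C10–C20 and C9–C11 bonds are cut together. Both lie on the C9–C10 bond that flanks the C8 carbonyl, so 2 can add to the enone of 11 and the resulting enolate can be alkylated by 12. Two skeletal bonds and two stereocentres are removed in one operation. The forward step must give the cis ring fusion, the β configuration at C9, and alkylation at C9 rather than at C7.

11 to 9: the C9=C10 double bond is cut by a retro-aldol condensation. This opens ring B and leaves a monocyclic 1,5-diketone with only the C5 stereocentre. The forward step must close the ring without epimerising C5.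

9 to 8 to 6 and 7: the C8 carbonyl is traced to an alkenyl boronate and the C7=C8 bond is cut by retro-metathesis. An allyl group is one carbon short of a 3-oxobutyl group, and 7 supplies that carbon together with the latent carbonyl in two steps. The demand is a cross-metathesis with a 1,1-disubstituted partner.

6 to 5: the C5–C6 bond is cut. The only ring stereocentre made by a reagent is thus placed in a catalytic, enantioselective decarboxylative allylation. The demand is high enantioselectivity for a tertiary α-centre next to a quaternary carbon, under conditions that do not epimerise it.

5 to 1, 2 and 3: one C4–methyl bond and the O–acyl bond are cut. Conjugate addition creates the gem-dimethyl carbon and at the same time fixes the enolate on the correct side of the carbonyl. The demand is O-acylation, not C-acylation, of 4.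

## Other disconnections considered

Alternative 1: Ring B is cut at C5–C6 and C9–C10. The fragments are the ring A enal A1 (the formyl group on C10 stands for the angular methyl) and the 2-silyloxy diene A2 (C6=C7–C8=C9, with the C8 methyl and the complete C11–C15 chain, C13 already S). The forward step would be a catalytic asymmetric Diels–Alder reaction, for example with a chiral oxazaborolidinium Lewis acid on the formyl group, giving adduct A3.
- In its favour: suprafacial addition to the cyclic dienophile makes the ring fusion cis by necessity. The (E)-diene in an endo transition state would place the C9 chain cis to the formyl group. The step is convergent, and C5, C9 and C10 would be set together under catalyst control.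
- Against it here: C5 of A1 is neopentyl and C10 becomes quaternary, so the dienophile is very hindered, and α-substituted enals do not reliably react endo. A3 also has three wrong oxidation levels. The formyl group must be reduced to methyl at a neopentyl position, the C7 oxygen must be removed, and C8 must be hydroxylated on the α face. A Rubottom-type oxidation of the enol ether would leave a C7 ketone to delete next to a tertiary alcohol. C15 must also be raised to the acid.
- Comparison: on structure, A3 holds more of the target than 14 and sets three ring stereocentres against two, so it is the better plan on convergence. On mechanism, the concerted cycloaddition guarantees the cis fusion, whereas the chosen plan relies on a facial preference, and on this point too the alternative is better. On step economy, the redox corrections after A3 and the synthesis of A2 should outweigh the linear side-chain construction of the chosen plan, and the cycloaddition itself is the less certain reaction.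

Alternative 2: The C9–C10 bond is cut together with a temporary C9–C20 bond. The forward step would treat diazoketone A4 with Rh2(OAc)4; the carbenoid at C9 would add to the exocyclic C10=C20 alkene and give the cyclopropyl ketone A5. Dissolving-metal cleavage of the C9–C20 bond would then release the angular methyl and the same C8–C9 enolate as 13, to be allylated as in the chosen plan.
- In its favour: the quaternary centre is made intramolecularly without a cuprate. The precursor has no enone, so C5 in A4 is only allylic and cannot epimerise as it might in 11; on this point the alternative is better.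
- Against it here: A4 needs a diazoalkane and several more steps from 6 (methylenation, chain oxidation, acid activation). The tether can reach either face of the exocyclic alkene, so the cis fusion is not enforced. C–H insertion competes. The reductive opening must select the C9–C20 bond and stop at the ketone. The C9 allylation then faces the same facial question as in the chosen plan.
- Comparison: on structure, A5 is 14 without the allyl group. On mechanism, two operations replace one flask. On step economy, it is clearly longer. It is equal to the chosen plan in the regiochemical definition of the enolate and in the whole endgame.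

Alternative 3: The C9–C10 bond is cut as the product bond of a [3,3] shift that breaks C2–C7 of a bicyclo[2.2.2]octene. The forward step would treat bicyclooctenol A6 with KH and 18-crown-6; the alkoxide would rearrange through the boat transition state that the bicycle enforces, and the C7–C8 enolate would be oxidised at C8 by a sulfonyloxaziridine to give A7.
- In its favour: the rigid template turns directly into the cis-decalin, with C5 and C10 fixed by the bicycle and C9 by the alkene geometry. A boat analysis calls for the (Z)-alkenyl group, which is why A6 is drawn so. The C8 oxygen is introduced in the same flask and the whole side chain is already present. Up to four stereocentres would be set in one operation against two, and on this point the alternative is better.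
- Against it here: A6 needs an enantiopure bicyclooctenone, normally made racemic from a masked ortho-quinone. It also needs face-selective addition of a geometrically pure (Z)-trisubstituted alkenyl metal that already carries C13. A7 has oxygen at C2 and C7 that must both be removed, the latter next to a tertiary alcohol that can undergo ketol rearrangement. The oxidant would have to reach the enolate from the α face, which may not be the accessible one. C15 must still be oxidised.
- Comparison: on structure and stereospecificity, the sigmatropic step is superior to the chosen conjugate addition. On mechanism, both are well precedented. On step economy, the two deoxygenations and the preparation of A6 should make it longer than the chosen plan.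

Key step: step 6

Assumptions:
- Labdane numbering of the target is used for all bicyclic compounds. β is the face of ring B that carries the C10 methyl, and "5-epi-labdane" means the labdane skeleton with 5β-H.
- The enantiomer of the ligand that gives the (R)-ketone is used in step 2.

## Route

Step 1
Reactants: 1 3-methylcyclohex-2-en-1-one; 2 lithium dimethylcuprate; 3 allyl chloroformate
Product: 5 allyl 3,3-dimethylcyclohex-1-en-1-yl carbonate, via lithium enolate 4 (not isolated)
Conditions: 2 (1.2 equiv, from MeLi and CuI), Et2O, 0 °C; then TMEDA, 3, THF, −78 °C → 0 °C
Reagents that add atoms: none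
Why: Conjugate addition of the cuprate to the β-methyl enone places the second methyl on the future C4 and gives the regiodefined lithium enolate 4, which the chloroformate should acylate on oxygen because its carbon terminus is shielded by the new quaternary centre (conjugate addition with enolate O-acylation); no stereocentre is formed.

Step 2
Reactants: 5 allyl 3,3-dimethylcyclohex-1-en-1-yl carbonate
Product: 6 (R)-2-allyl-3,3-dimethylcyclohexan-1-one
Conditions: Pd2(dba)3·CHCl3 (2.5 mol%), trans-N,N'-(9,10-dihydro-9,10-ethanoanthracene-11,12-diyl)bis[2-(diphenylphosphino)benzamide] (5.5 mol%, enantiomer giving (R)-6), 1,4-dioxane, rt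
Reagents that add atoms: none
Why: Zerovalent palladium ionises the allyl carbonate, CO2 is lost and the π-allylpalladium enolate ion pair recombines at carbon inside the chiral pocket of the ligand (decarboxylative asymmetric allylic alkylation of an allyl enol carbonate); the neutral conditions keep the enolate regiochemistry and should not epimerise the new tertiary centre, the future C5 (R), whose configuration is set by the ligand.

Step 3
Reactants: 6 (R)-2-allyl-3,3-dimethylcyclohexan-1-one; 7 isopropenylboronic acid pinacol ester
Product: 8 (R)-3,3-dimethyl-2-[3-(4,4,5,5-tetramethyl-1,3,2-dioxaborolan-2-yl)but-2-en-1-yl]cyclohexan-1-one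
Conditions: second-generation Grubbs catalyst RuCl2(H2IMes)(PCy3)(=CHPh) (5 mol%), 7 (3 equiv), CH2Cl2, 40 °C
Reagents that add atoms: none
Why: Olefin cross-metathesis of the terminal alkene with a 1,1-disubstituted alkenyl boronate that does not homodimerise should give the trisubstituted alkenyl boronate with loss of ethylene; the ketone and the stereocentre are not involved, and the alkene geometry is irrelevant because it is destroyed in step 4.

Step 4
Reactants: 8 (R)-3,3-dimethyl-2-[3-(4,4,5,5-tetramethyl-1,3,2-dioxaborolan-2-yl)but-2-en-1-yl]cyclohexan-1-one
Product: 9 (R)-3,3-dimethyl-2-(3-oxobutyl)cyclohexan-1-one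
Conditions: H2O2 (30% aq.), NaHCO3, THF/H2O, 0 °C → rt
Reagents that add atoms: hydrogen peroxide, OO
Why: Oxidation of the carbon–boron bond (as in hydroboration–oxidation) gives an enol that tautomerises to the methyl ketone, so the allyl group has become the 3-oxobutyl chain in two steps with the extra carbon supplied by 7; bicarbonate buffering avoids enolisation towards the α-stereocentre.

Step 5
Reactants: 9 (R)-3,3-dimethyl-2-(3-oxobutyl)cyclohexan-1-one
Product: 11 (4aR)-5,5-dimethyl-4,4a,5,6,7,8-hexahydronaphthalen-2(3H)-one, via ketol 10 (not isolated)
Conditions: KOH (0.2 equiv), MeOH, 0 °C → rt, stopped at full conversion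
Reagents that add atoms: none
Why: Intramolecular aldol condensation (the ring-closing half of a Robinson annulation): the methyl ketone enolate attacks the ring carbonyl through a six-membered transition state and ketol 10 loses water to give the conjugated C9=C10 enone. The tertiary hydrogen at C5 is hindered by the adjacent gem-dimethyl group and should survive brief exposure to cold methanolic base.

Step 6
Reactants: 11 (4aR)-5,5-dimethyl-4,4a,5,6,7,8-hexahydronaphthalen-2(3H)-one; 2 lithium dimethylcuprate; 12 allyl bromide
Product: 14 cis-fused 9β-allyl-4,4,10β-trimethyldecalin-8-one (5R,9R,10S; target numbering), via lithium enolate 13 (not isolated)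
Conditions: 2 (1.5 equiv, from MeLi and CuI), Et2O, −20 → 0 °C; then 12 (5 equiv), THF/DMPU, −30 °C → rt
Reagents that add atoms: none
Why: The cuprate forms a π-complex with the C9=C10 enone and transfers methyl to C10 (β-cupration followed by reductive elimination), leaving the lithium enolate 13 with its double bond fixed between C8 and C9, which then attacks 12 at C9 in an SN2 alkylation. The closest known reaction type is the conjugate addition of lithium dialkylcuprates to Δ1(9)-2-octalones with alkylation of the regiodefined enolate in the same flask (three-component coupling). No ring is closed. C10 is controlled by the existing C5 centre: delivery of methyl anti to H5 would place the incoming copper-bound methyl 1,3-diaxial to the axial C4 methyl of ring A, so methyl should enter syn to H5, as is usual for such octalones, and give the cis-fused enolate (10S). C9 is controlled by the new ring fusion: the α face of the enolate is covered by ring A (the C5–C4 bond with its methyl groups is syn-axial to an α trajectory at C9), so 12 should approach the convex β face, which is also the axial mode anti to the C10–C1 bond in the alternative half-chair, giving the 9β-allyl ketone (9R). The step needs regioselectivity for C9 over C7, C-alkylation over O-alkylation and mono-alkylation over dialkylation. These are secured by generating the enolate specifically and aprotically through the conjugate addition, and by using an excess of a reactive allylic bromide with a dipolar cosolvent at low temperature, so that alkylation outruns proton transfer between 13 and 14. The C8 carbonyl is left for the later construction of the tertiary acetate.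

Step 7
Reactants: 14 cis-fused 9β-allyl-4,4,10β-trimethyldecalin-8-one
Product: 16 (8-oxo-4,4,10β-trimethyl-cis-decalin-9β-yl)acetaldehyde (5R,9R,10S), via methoxy hydroperoxide 15 (not isolated)
Conditions: O3, NaHCO3, CH2Cl2/MeOH, −78 °C; then Me2S, −78 °C → rt
Reagents that add atoms: ozone, [O-][O+]=O
Why: Ozonolysis cleaves the only alkene; in methanol the carbonyl oxide is trapped as the methoxy hydroperoxide 15, which dimethyl sulfide reduces to the aldehyde under neutral conditions that leave the ketone and the C9 centre alone.

Step 8
Reactants: 16 (8-oxo-4,4,10β-trimethyl-cis-decalin-9β-yl)acetaldehyde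
Product: 17 cis-fused 9β-(2-hydroxyethyl)-4,4,10β-trimethyldecalin-8-one (5R,9R,10S)
Conditions: NaBH4 (0.3 equiv), MeOH/CH2Cl2, −78 °C
Reagents that add atoms: none
Why: Borohydride at low temperature reduces an aldehyde much faster than a ketone, and this ketone is flanked by the substituted C9 and the quaternary C10 (chemoselective carbonyl reduction); the product may sit partly as its cyclic hemiketal, which does not matter for step 9.

Step 9
Reactants: 17 cis-fused 9β-(2-hydroxyethyl)-4,4,10β-trimethyldecalin-8-one
Product: 18 cis-fused 9β-(2-bromoethyl)-4,4,10β-trimethyldecalin-8-one (5R,9R,10S)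
Conditions: CBr4, PPh3, CH2Cl2, 0 °C
Reagents that add atoms: carbon tetrabromide, BrC(Br)(Br)Br
Why: Appel reaction: the primary alcohol is activated as an alkoxyphosphonium ion and displaced by bromide under neutral conditions, so the ketone is not enolised, C9 is not epimerised and no cyclopropane can form from the γ-bromo ketone.

Step 10
Reactants: 18 cis-fused 9β-(2-bromoethyl)-4,4,10β-trimethyldecalin-8-one
Product: 19 cis-fused 9β-(2-bromoethyl)-4,4,10β-trimethyl-8-methylenedecalin (5R,9S,10S)
Conditions: Zn, CH2Br2, TiCl4, THF/CH2Cl2, 0 °C → rt
Reagents that add atoms: dibromomethane, BrCBr
Why: Methylenation with the geminal dizinc reagent activated by TiCl4 (Lombardo–Takai type) is non-basic, so the hindered, enolisable ketone should become the exocyclic alkene without epimerisation at C9, and the unactivated primary bromide is inert to zinc under these conditions. The alkene now masks the tertiary alcohol during the organometallic step.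

Step 11
Reactants: 19 cis-fused 9β-(2-bromoethyl)-4,4,10β-trimethyl-8-methylenedecalin; 20 (S)-β-butyrolactone
Product: 22 (13S)-5-epi-labd-8(17)-en-15-oic acid (5R,9S,10S,13S), via Grignard reagent 21 (not isolated)
Conditions: Mg, THF, 40 °C; then CuBr·SMe2 (10 mol%), 20 (1.5 equiv), THF/Me2S, −30 → 0 °C; then dilute HCl
Reagents that add atoms: none
Why: Magnesium insertion gives the primary Grignard reagent 21 (a 4-pentenyl-type system that does not cyclise), and under copper catalysis the soft organocopper species attacks the β-carbon of the lactone with alkyl–oxygen cleavage and inversion (SN2 opening of β-lactones by organocopper reagents). The (S)-lactone therefore gives the 13S acid, the descriptor staying S only because the priorities change, and the remote stereocentre is taken from the chiral pool.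

Step 12
Reactants: 22 (13S)-5-epi-labd-8(17)-en-15-oic acid
Product: 23 (13S)-8α,17-epoxy-5-epi-labdan-15-oic acid (5R,8R,9R,10S,13S)
Conditions: mCPBA, Na2HPO4, CH2Cl2, 0 °C
Reagents that add atoms: 3-chloroperoxybenzoic acid, OOC(=O)c1cccc(Cl)c1
Why: Prilezhaev epoxidation of the only alkene; the peracid should approach C8 on the α face, away from the angular C10 methyl that is syn-axial to the β lobe of the exocyclic alkene, as in the trans-labdane series, giving the 8α,17-epoxide.

Step 13
Reactants: 23 (13S)-8α,17-epoxy-5-epi-labdan-15-oic acid
Product: 24 (13S)-8α-hydroxy-5-epi-labdan-15-oic acid (5R,8R,9R,10S,13S)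
Conditions: LiEt3BH (4 equiv), THF, 0 °C → rt; then dilute HCl to pH 4, 0 °C
Reagents that add atoms: none
Why: LiEt3BH first deprotonates the acid to a carboxylate that it reduces only very slowly, and then opens the epoxide by hydride attack at the unhindered C17 (SN2 reduction of an epoxide), giving the tertiary 8α-alcohol with the β-methyl group; C8 keeps the configuration set in step 12.

Step 14
Reactants: 24 (13S)-8α-hydroxy-5-epi-labdan-15-oic acid
Product: 26 (13S)-8α-acetoxy-5-epi-labdan-15-oic acid (5R,8R,9R,10S,13S; the target), via mixed anhydride 25 (not isolated)
Conditions: Ac2O, DMAP, Et3N, CH2Cl2, 40 °C; then THF/H2O, NaHCO3, rt; then dilute HCl to pH 4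
Reagents that add atoms: acetic anhydride, CC(=O)OC(C)=O
Why: DMAP-catalysed acylation through the acetylpyridinium ion is the standard way to esterify a hindered tertiary alcohol; the carboxylic acid is converted in passing into mixed anhydride 25, which aqueous bicarbonate hydrolyses back to the acid while the tertiary acetate stays.

## Compound list

1 | 3-methylcyclohex-2-en-1-one | CC1=CC(=O)CCC1 | starting material
2 | lithium dimethylcuprate (made in the flask from MeLi and CuI just before use) | [Li+].C[Cu-]C | starting material
3 | allyl chloroformate | C=CCOC(=O)Cl | starting material
4 | lithium 3,3-dimethylcyclohex-1-en-1-olate | [Li]OC1=CC(C)(C)CCC1 | intermediate (not isolated)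
5 | allyl 3,3-dimethylcyclohex-1-en-1-yl carbonate | C=CCOC(=O)OC1=CC(C)(C)CCC1 | intermediate
6 | (R)-2-allyl-3,3-dimethylcyclohexan-1-one | C=CC[C@H]1C(=O)CCCC1(C)C | intermediate
7 | isopropenylboronic acid pinacol ester | CC(=C)B1OC(C)(C)C(C)(C)O1 | starting material
8 | (R)-3,3-dimethyl-2-[3-(4,4,5,5-tetramethyl-1,3,2-dioxaborolan-2-yl)but-2-en-1-yl]cyclohexan-1-one (alkene geometry left open, both isomers converge) | CC(=CC[C@H]1C(=O)CCCC1(C)C)B1OC(C)(C)C(C)(C)O1 | intermediate
9 | (R)-3,3-dimethyl-2-(3-oxobutyl)cyclohexan-1-one | CC(=O)CC[C@H]1C(=O)CCCC1(C)C | intermediate
10 | (4aR)-8a-hydroxy-5,5-dimethyloctahydronaphthalen-2(1H)-one (either C8a epimer) | O=C1CC[C@@H]2C(C)(C)CCCC2(O)C1 | intermediate (not isolated)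
11 | (4aR)-5,5-dimethyl-4,4a,5,6,7,8-hexahydronaphthalen-2(3H)-one (C2 = C8, C1 = C9, C8a = C10, C4a = C5 of the target) | O=C1CC[C@@H]2C(C)(C)CCCC2=C1 | intermediate
12 | allyl bromide | C=CCBr | starting material
13 | lithium C8–C9 enolate of cis-fused 4,4,10β-trimethyldecalin-8-one (5R,10S) | [Li]OC1=C[C@@]2(C)CCCC(C)(C)[C@H]2CC1 | intermediate (not isolated)
14 | cis-fused 9β-allyl-4,4,10β-trimethyldecalin-8-one, (1R,4aR,8aS)-1-allyl-5,5,8a-trimethyloctahydronaphthalen-2(1H)-one | O=C1CC[C@@H]2C(C)(C)CCC[C@]2(C)[C@H]1CC=C | intermediate
15 | cis-fused 9β-(2-hydroperoxy-2-methoxyethyl)-4,4,10β-trimethyldecalin-8-one (epimers at the peroxy carbon) | O=C1CC[C@@H]2C(C)(C)CCC[C@]2(C)[C@H]1CC(OC)OO | intermediate (not isolated)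
16 | (8-oxo-4,4,10β-trimethyl-cis-decalin-9β-yl)acetaldehyde (5R,9R,10S) | O=C1CC[C@@H]2C(C)(C)CCC[C@]2(C)[C@H]1CC=O | intermediate
17 | cis-fused 9β-(2-hydroxyethyl)-4,4,10β-trimethyldecalin-8-one (5R,9R,10S) | O=C1CC[C@@H]2C(C)(C)CCC[C@]2(C)[C@H]1CCO | intermediate
18 | cis-fused 9β-(2-bromoethyl)-4,4,10β-trimethyldecalin-8-one (5R,9R,10S) | O=C1CC[C@@H]2C(C)(C)CCC[C@]2(C)[C@H]1CCBr | intermediate
19 | cis-fused 9β-(2-bromoethyl)-4,4,10β-trimethyl-8-methylenedecalin (5R,9S,10S) | C=C1CC[C@@H]2C(C)(C)CCC[C@]2(C)[C@H]1CCBr | intermediate
20 | (S)-β-butyrolactone, (S)-4-methyloxetan-2-one | C[C@H]1CC(=O)O1 | starting material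
21 | [2-(4,4,10β-trimethyl-8-methylene-cis-decalin-9β-yl)ethyl]magnesium bromide | C=C1CC[C@@H]2C(C)(C)CCC[C@]2(C)[C@H]1CC[Mg]Br | intermediate (not isolated)
22 | (13S)-5-epi-labd-8(17)-en-15-oic acid (5β-H, 9β chain, 10β-CH3) | C=C1CC[C@@H]2C(C)(C)CCC[C@]2(C)[C@H]1CC[C@H](C)CC(=O)O | intermediate
23 | (13S)-8α,17-epoxy-5-epi-labdan-15-oic acid | C1O[C@@]12CC[C@@H]3C(C)(C)CCC[C@]3(C)[C@H]2CC[C@H](C)CC(=O)O | intermediate
24 | (13S)-8α-hydroxy-5-epi-labdan-15-oic acid | O[C@]1(C)CC[C@@H]2C(C)(C)CCC[C@]2(C)[C@H]1CC[C@H](C)CC(=O)O | intermediate
25 | acetic (13S)-8α-acetoxy-5-epi-labdan-15-oic anhydride | CC(=O)O[C@]1(C)CC[C@@H]2C(C)(C)CCC[C@]2(C)[C@H]1CC[C@H](C)CC(=O)OC(C)=O | intermediate (not isolated)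
26 | (13S)-8α-acetoxy-5-epi-labdan-15-oic acid, (3S)-5-[(1R,2R,4aR,8aS)-2-acetoxy-2,5,5,8a-tetramethyldecahydronaphthalen-1-yl]-3-methylpentanoic acid | CC(=O)O[C@]1(C)CC[C@@H]2C(C)(C)CCC[C@]2(C)[C@H]1CC[C@H](C)CC(=O)O | target

## Step count and least certain steps

Total: 14 steps. Longest linear sequence: 14 steps, from 1 to 26; 2, 3, 7, 12 and 20 enter as reagents or building blocks.

**Step 6 (key step).** The enolate carbon C9 is next to a quaternary centre, so its alkylation is slow. Proton transfer between 13 and 14 can then compete, which would erode the regiochemistry (allylation at C7, dialkylation) and return unalkylated cis-decalone. The facial preference at C9 also rests on a conformational argument for a flexible cis-decalin and may be incomplete. Fallback: starting from 11, the conjugate addition of 2 is run as before but the enolate is trapped on oxygen with 3 to give the allyl enol carbonate of cis-fused 4,4,10β-trimethyldecalin-8-one F1. Treatment of F1 with Pd(PPh3)4 in THF then effects a decarboxylative allylation in which the C9–C11 bond forms inside a π-allylpalladium enolate ion pair, so no free enolate can equilibrate. If the facial ratio at C9 is poor, the chiral ligand of step 2 can be used as the enantiomer matched to the substrate. The fallback returns to the route at 14.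

**Step 2.** Carbon–carbon bond formation at a centre next to a quaternary carbon may be slow enough for proton transfer within the ion pair to compete. That would lower the enantiomeric purity or give 3,3-dimethylcyclohexanone and diallylated ketone. Fallback by resolution: starting from 1, conjugate addition of 2 followed by alkylation of the enolate with 12 gives racemic 2-allyl-3,3-dimethylcyclohexan-1-one F2. Reduction with LiB(s-Bu)3H gives racemic cis-2-allyl-3,3-dimethylcyclohexan-1-ol F3. Acylation with vinyl acetate and lipase B from Candida antarctica should, by the usual preference of this enzyme for (1R)-cycloalkanols, leave (1S,2R)-2-allyl-3,3-dimethylcyclohexan-1-ol F4 unreacted and convert the other enantiomer into (1R,2S)-2-allyl-3,3-dimethylcyclohexyl acetate F5. After separation, oxidation of F4 with Dess–Martin periodinane returns to the route at 6.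

**Step 3.** The 1,1-disubstituted boronate is a sluggish metathesis partner, so homodimerisation of 6 and migration of the terminal double bond may take over. Fallback with classical chain extension: starting from 6, hydroboration of the terminal alkene with (c-C6H11)2BH and oxidation with H2O2/NaHCO3 gives (R)-2-(3-hydroxypropyl)-3,3-dimethylcyclohexan-1-one F6. Dess–Martin oxidation gives 3-[(1R)-2,2-dimethyl-6-oxocyclohexyl]propanal F7. Aldehyde-selective methylation with MeTi(OiPr)3 gives (2R)-2-(3-hydroxybutyl)-3,3-dimethylcyclohexan-1-one F8, and a second Dess–Martin oxidation returns to the route at 9.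

**Step 11.** The Grignard reagent may attack the acyl carbon of the lactone (ketone and tertiary alcohol by-products) or act as a base and open the lactone to crotonate. Wurtz coupling may also occur during magnesium insertion. Fallback with a chiral auxiliary in place of the chiral-pool electrophile: starting from 19, the Grignard reagent 21 is added with CuBr·SMe2 to (S)-3-[(E)-but-2-enoyl]-4-phenyloxazolidin-2-one F9. In the chelated s-cis form, F9 is expected to be attacked anti to the phenyl group, giving the 13S conjugate adduct, the N-acyl oxazolidinone of (13S)-5-epi-labd-8(17)-en-15-oic acid F10. Cleavage with LiOH/H2O2 returns to the route at 22.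

**Step 12.** The cis-decalin can populate a second chair–chair form in which ring A covers the α face of C8, so the facial selectivity of the epoxidation may be low or reversed. Fallback that inverts the sense of oxygen delivery: starting from 22, NBS in aqueous THF should form the bromonium ion on the more accessible face and water should open it at the tertiary C8 from the opposite side. If the accessible face is β, this gives (13S)-17-bromo-8α-hydroxy-5-epi-labdan-15-oic acid F11. K2CO3 in MeOH then closes F11 to the α-epoxide, returning to the route at 23.

## Further compounds

F1 | step 6 | allyl enol carbonate of cis-fused 4,4,10β-trimethyldecalin-8-one (C8–C9 enol, 5R,10S) | C=CCOC(=O)OC1=C[C@@]2(C)CCCC(C)(C)[C@H]2CC1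
F2 | step 2 | racemic 2-allyl-3,3-dimethylcyclohexan-1-one | C=CCC1C(=O)CCCC1(C)C
F3 | step 2 | racemic cis-2-allyl-3,3-dimethylcyclohexan-1-ol (relative configuration shown) | C=CC[C@H]1[C@@H](O)CCCC1(C)C
F4 | step 2 | (1S,2R)-2-allyl-3,3-dimethylcyclohexan-1-ol | C=CC[C@H]1[C@@H](O)CCCC1(C)C
F5 | step 2 | (1R,2S)-2-allyl-3,3-dimethylcyclohexyl acetate | C=CC[C@@H]1[C@H](OC(C)=O)CCCC1(C)C
F6 | step 3 | (R)-2-(3-hydroxypropyl)-3,3-dimethylcyclohexan-1-one | OCCC[C@H]1C(=O)CCCC1(C)C
F7 | step 3 | 3-[(1R)-2,2-dimethyl-6-oxocyclohexyl]propanal | O=CCC[C@H]1C(=O)CCCC1(C)C
F8 | step 3 | (2R)-2-(3-hydroxybutyl)-3,3-dimethylcyclohexan-1-one (carbinol epimers) | CC(O)CC[C@H]1C(=O)CCCC1(C)C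
F9 | step 11 | (S)-3-[(E)-but-2-enoyl]-4-phenyloxazolidin-2-one | C/C=C/C(=O)N1[C@@H](c2ccccc2)COC1=O
F10 | step 11 | (S)-3-[(13S)-5-epi-labd-8(17)-en-15-oyl]-4-phenyloxazolidin-2-one | C=C1CC[C@@H]2C(C)(C)CCC[C@]2(C)[C@H]1CC[C@H](C)CC(=O)N1[C@@H](c2ccccc2)COC1=O
F11 | step 12 | (13S)-17-bromo-8α-hydroxy-5-epi-labdan-15-oic acid | O[C@]1(CBr)CC[C@@H]2C(C)(C)CCC[C@]2(C)[C@H]1CC[C@H](C)CC(=O)O
A1 | alternative 1 | 3,3-dimethylcyclohex-1-ene-1-carbaldehyde | O=CC1=CC(C)(C)CCC1
A2 | alternative 1 | (3E,7S)-2-(tert-butyldimethylsilyloxy)-3,7-dimethyl-9-(triisopropylsilyloxy)nona-1,3-diene | C=C(O[Si](C)(C)C(C)(C)C)/C(C)=C/CC[C@H](C)CCO[Si](C(C)C)(C(C)C)C(C)C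
A3 | alternative 1 | cis-fused angular formyl adduct with C7 silyl enol ether and C15 silyl ether | CC1=C(O[Si](C)(C)C(C)(C)C)C[C@@H]2C(C)(C)CCC[C@]2(C=O)[C@H]1CC[C@H](C)CCO[Si](C(C)C)(C(C)C)C(C)C
A4 | alternative 2 | 1-diazo-4-[(1R)-2,2-dimethyl-6-methylenecyclohexyl]butan-2-one | [N-]=[N+]=CC(=O)CC[C@@H]1C(C)(C)CCCC1=C
A5 | alternative 2 | tricyclic cyclopropyl ketone with the C9–C10–C20 ring (9,20-cyclo-4,4-dimethyl-cis-decalin-8-one) | O=C1CC[C@@H]2C(C)(C)CCC[C@@]23C[C@@H]13
A6 | alternative 3 | 1-methoxy-5,8,8-trimethyl-2-[(2Z,6S)-8-(tert-butyldimethylsilyloxy)-6-methyloct-2-en-2-yl]bicyclo[2.2.2]oct-5-en-2-ol, alkenyl group syn to the C5=C6 bridge | CO[C@@]12CC(C)(C)[C@@H](C[C@]1(O)/C(C)=C\CC[C@H](C)CCO[Si](C)(C)C(C)(C)C)C(C)=C2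
A7 | alternative 3 | cis-fused 8-hydroxy-7-ketone with C2 methyl enol ether and C15 silyl ether | O[C@]1(C)C(=O)C[C@@H]2C(C)(C)CC(OC)=C[C@]2(C)[C@H]1CC[C@H](C)CCO[Si](C)(C)C(C)(C)C
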